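**Plan** (numbering: ring O1, O2, C3 hemiketal, C4 CHMe, C5 CH2, C6 quaternary; C2/C1 = acetate arm; C7, C8 … = side chain)

- Retrosynthesis: the 3-hydroxy-1,2-dioxane is opened to its ring-chain tautomer, a γ-hydroperoxy ketone, which is O2 inserted into the C3–C6 bond of a cyclobutanol. Further cuts are C2–C3 (acetate aldol), C4–CH3 (enolate methylation), C3–C4 together with C5–C6 ([2+2] of a keteniminium ion with ethylene), C6–C7 (amide alkylation) and C9–C10 (Grignard coupling).
- Enabling feature: C3 (ketone oxidation level) and the fully substituted peroxide carbon C6 are 1,4-related through C4–C5. C3/C6 therefore map onto the carbonyl and α-carbon of a ketene equivalent and C4–C5 onto an alkene; the cyclobutane C3–C6 bond is a temporary helper, later replaced by the O1–O2 bridge.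
- Forward: side chain → α-branched amide → cyclobutanone (temporary four-membered ring) → C4 methylation → acetate addition at C3 → aerobic ring expansion, which closes the only ring of the target, the 1,2-dioxane, last.
- Stereochemistry: C8 comes from commercial (S)-1-bromo-3-chloro-2-methylpropane. C3 is set relative to C4 by ring-chain equilibration (axial anomeric OH), and C4 is equilibrated through the enol toward the chair with the long side chain equatorial at C6. C6 is not controlled: a planar tertiary radical captures O2 with no facial bias, so the (6S) series is secured only by separation in step 8.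

Key step: step 4

Assumption: for a given C6 configuration, the target arrangement (axial anomeric C3–OH cis to an equatorial C4 methyl, larger C6 substituent equatorial) is the thermodynamically preferred peroxyhemiketal and can be reached by equilibration; the preference over the isomer with the side chain axial is expected to be modest.

Step 1
Reactants: 1 (7-bromoheptyl)benzene; 2 (S)-1-bromo-3-chloro-2-methylpropane
Product: 4 [(9R)-10-chloro-9-methyldecyl]benzene, via 7-phenylheptylmagnesium bromide 3 (not isolated)
Conditions: Mg, THF, reflux; then 2, Li2CuCl4 (cat.), THF, −10 to 0 °C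
Reagents that add atoms: none
Why: Copper-catalysed sp3–sp3 Grignard cross-coupling should occur at the C–Br bond only and leave the C–Cl bond for step 2; the methyl-bearing centre (C8 of the target) is not involved, so its configuration is carried over from 2 (the descriptor changes from S to R only through the priority change).

Step 2
Reactants: 4 [(9R)-10-chloro-9-methyldecyl]benzene
Product: 5 [(9R)-10-iodo-9-methyldecyl]benzene
Conditions: NaI, 2-butanone, reflux
Reagents that add atoms: sodium iodide, [Na+].[I-]
Why: Finkelstein halide exchange should turn the sluggish β-branched primary chloride into the iodide needed for enolate alkylation, without touching the stereocentre.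

Step 3
Reactants: 6 N,N-dimethylpropanamide; 5 [(9R)-10-iodo-9-methyldecyl]benzene
Product: 8 (4R)-N,N,2,4-tetramethyl-12-phenyldodecanamide (both C2 epimers), via lithium amide enolate 7 (not isolated)
Conditions: LiN(i-Pr)2, THF, −78 °C; then 5, −78 °C to rt
Reagents that add atoms: none
Why: SN2 alkylation of the lithium amide enolate by the primary iodide should form the C6–C7 bond; the new α-centre forms as both epimers, which is immaterial because it becomes sp2 in step 4.

Step 4
Reactants: 8 (4R)-N,N,2,4-tetramethyl-12-phenyldodecanamide; 9 ethylene
Product: 12 2-methyl-2-[(2R)-2-methyl-10-phenyldecyl]cyclobutan-1-one (both C2 epimers), via keteniminium triflate 10 (not isolated), via cyclobutaniminium triflate 11 (not isolated)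
Conditions: Tf2O, 2,4,6-collidine, ClCH2CH2Cl, −20 °C to rt; 9 (1 atm), reflux; then H2O, reflux
Reagents that add atoms: water, O
Why: O-triflation of the amide and collidine-mediated loss of triflic acid give keteniminium ion 10; its electrophilic central carbon (future C3) is attacked by ethylene while the enamine-type terminus (future C6) closes on the developing cationic carbon, so the C3–C4 and C5–C6 bonds form in one asynchronous [2+2] event, and iminium 11 is hydrolysed to the ketone on work-up. The closest known reaction type is the keteniminium–alkene [2+2] cycloaddition that converts α-branched tertiary amides into 2,2-disubstituted cyclobutanones. The four-membered carbocycle is closed by intermolecular [2+2] cycloaddition, the second C–C bond completing the ring. The quaternary carbon C6 is created without control and none is needed, because this centre is planarised as a radical in step 7; the remote C8 centre is untouched. The step needs chemoselectivity for cycloaddition over proton loss or self-condensation, which the fully substituted α-carbon of 10 (no α-hydrogen, hence no ynamine formation) and the high electrophilicity of the keteniminium ion toward an unactivated alkene should secure; regiochemistry is not an issue because ethylene is symmetrical.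

Step 5
Reactants: 12 2-methyl-2-[(2R)-2-methyl-10-phenyldecyl]cyclobutan-1-one
Product: 14 2,4-dimethyl-2-[(2R)-2-methyl-10-phenyldecyl]cyclobutan-1-one (diastereomer mixture), via lithium cyclobutanone enolate 13 (not isolated)
Conditions: LiN(i-Pr)2, THF, −78 °C; MeI, −78 to 0 °C
Reagents that add atoms: iodomethane, CI
Why: Kinetic enolate alkylation: the quaternary C6 leaves C4 as the only enolisable position, so methylation can only occur there; the C4 configuration is not controlled here because it is equilibrated in step 8.

Step 6
Reactants: 14 2,4-dimethyl-2-[(2R)-2-methyl-10-phenyldecyl]cyclobutan-1-one; 15 methyl acetate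
Product: 18 methyl 2-[1-hydroxy-2,4-dimethyl-2-[(2R)-2-methyl-10-phenyldecyl]cyclobutyl]acetate (diastereomer mixture), via lithium enolate of methyl acetate 16 (not isolated), via lithium aldolate 17 (not isolated)
Conditions: 15, LiN(i-Pr)2, THF, −78 °C; then 14, −78 °C; aq. NH4Cl
Reagents that add atoms: none
Why: Aldol addition of the lithium ester enolate to the strained, highly electrophilic cyclobutanone carbonyl should give the tertiary cyclobutanol carrying the complete C1–C2 arm at C3; all diastereomers are carried on, since C3 and C6 lose their configuration in step 7.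

Step 7
Reactants: 18 methyl 2-[1-hydroxy-2,4-dimethyl-2-[(2R)-2-methyl-10-phenyldecyl]cyclobutyl]acetate
Product: 20 methyl 2-[3-hydroxy-4,6-dimethyl-6-[(2R)-2-methyl-10-phenyldecyl]-1,2-dioxan-3-yl]acetate (isomers at C3/C4/C6), via hydroperoxy keto ester 19 (not isolated)
Conditions: Co(acac)2 (cat.), O2 (1 atm), CH2Cl2, rt
Reagents that add atoms: dioxygen, O=O
Why: Cobalt-catalysed aerobic oxidative ring expansion of a cyclobutanol: the alkoxy radical at C3 undergoes strain-driven β-scission of the temporary C3–C6 bond toward the tertiary C6 radical, which captures triplet O2, and the resulting peroxide closes on the new C3 ketone (6-exo-trig hemiketalisation) to form the 1,2-dioxane; C6 is created from a planar radical without facial control, so both C6 epimers are expected.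

Step 8
Reactants: 20 methyl 2-[3-hydroxy-4,6-dimethyl-6-[(2R)-2-methyl-10-phenyldecyl]-1,2-dioxan-3-yl]acetate (isomers at C3/C4/C6)
Product: 22 methyl 2-[(3S,4R,6S)-3-hydroxy-4,6-dimethyl-6-[(2R)-2-methyl-10-phenyldecyl]-1,2-dioxan-3-yl]acetate (target), via hydroperoxy enol 21 (not isolated)
Conditions: TsOH·H2O (cat.), CH2Cl2, rt; then preparative HPLC
Reagents that add atoms: none
Why: Acid-catalysed ring-chain equilibration under thermodynamic control: ionisation of the C3–O2 bond opens the peroxyhemiketal to a protonated ketone that loses the C4 proton to give enol 21, and reprotonation at C4 followed by 6-exo-trig reclosure lets C3 and C4 (but not C6) equilibrate, so that within the (6S) series the chair with axial anomeric C3–OH, equatorial CH2CO2Me, equatorial C4–CH3 and the long side chain equatorial at C6 (the 3S,4R,6S target) should be favoured, though only modestly, over its 3,4-bis-epimer with the side chain axial; that isomer and the two (6R) isomers, all diastereomers of the target because of the fixed (R) centre in the side chain, are removed by HPLC, and the (3R,4S,6S) fraction can be resubjected to the equilibration.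

**Compound list**

1 | (7-bromoheptyl)benzene | BrCCCCCCCc1ccccc1 | starting material
2 | (S)-1-bromo-3-chloro-2-methylpropane | ClC[C@H](C)CBr | starting material
3 | 7-phenylheptylmagnesium bromide | Br[Mg]CCCCCCCc1ccccc1 | intermediate
4 | [(9R)-10-chloro-9-methyldecyl]benzene | ClC[C@H](C)CCCCCCCCc1ccccc1 | intermediate
5 | [(9R)-10-iodo-9-methyldecyl]benzene | IC[C@H](C)CCCCCCCCc1ccccc1 | intermediate
6 | N,N-dimethylpropanamide | CCC(=O)N(C)C | starting material
7 | lithium 1-(dimethylamino)prop-1-en-1-olate | CC=C(O[Li])N(C)C | intermediate
8 | (4R)-N,N,2,4-tetramethyl-12-phenyldodecanamide (both C2 epimers) | CN(C)C(=O)C(C)C[C@H](C)CCCCCCCCc1ccccc1 | intermediate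
9 | ethylene | C=C | starting material
10 | N-[(4R)-2,4-dimethyl-12-phenyldodec-1-en-1-ylidene]-N-methylmethanaminium triflate (keteniminium triflate) | C[N+](C)=C=C(C)C[C@H](C)CCCCCCCCc1ccccc1.[O-]S(=O)(=O)C(F)(F)F | intermediate
11 | N-methyl-N-[2-methyl-2-[(2R)-2-methyl-10-phenyldecyl]cyclobutylidene]methanaminium triflate | C[N+](C)=C1CCC1(C)C[C@H](C)CCCCCCCCc2ccccc2.[O-]S(=O)(=O)C(F)(F)F | intermediate
12 | 2-methyl-2-[(2R)-2-methyl-10-phenyldecyl]cyclobutan-1-one (both C2 epimers) | O=C1CCC1(C)C[C@H](C)CCCCCCCCc2ccccc2 | intermediate
13 | lithium 4-methyl-4-[(2R)-2-methyl-10-phenyldecyl]cyclobut-1-en-1-olate | [Li]OC1=CCC1(C)C[C@H](C)CCCCCCCCc2ccccc2 | intermediate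
14 | 2,4-dimethyl-2-[(2R)-2-methyl-10-phenyldecyl]cyclobutan-1-one (diastereomer mixture) | O=C1C(C)CC1(C)C[C@H](C)CCCCCCCCc2ccccc2 | intermediate
15 | methyl acetate | COC(C)=O | starting material
16 | lithium 1-methoxyethen-1-olate | COC(=C)O[Li] | intermediate
17 | lithium alkoxide of 18 (lithium aldolate) | COC(=O)CC1(O[Li])C(C)CC1(C)C[C@H](C)CCCCCCCCc2ccccc2 | intermediate
18 | methyl 2-[1-hydroxy-2,4-dimethyl-2-[(2R)-2-methyl-10-phenyldecyl]cyclobutyl]acetate (diastereomer mixture) | COC(=O)CC1(O)C(C)CC1(C)C[C@H](C)CCCCCCCCc2ccccc2 | intermediate
19 | methyl (8R)-6-hydroperoxy-4,6,8-trimethyl-3-oxo-16-phenylhexadecanoate (C4/C6 epimers) | COC(=O)CC(=O)C(C)CC(C)(OO)C[C@H](C)CCCCCCCCc1ccccc1 | intermediate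
20 | methyl 2-[3-hydroxy-4,6-dimethyl-6-[(2R)-2-methyl-10-phenyldecyl]-1,2-dioxan-3-yl]acetate (isomers at C3, C4, C6) | COC(=O)CC1(O)OOC(C)(C[C@H](C)CCCCCCCCc2ccccc2)CC1C | intermediate
21 | methyl (8R)-6-hydroperoxy-3-hydroxy-4,6,8-trimethyl-16-phenylhexadec-3-enoate (C6 epimers, both alkene geometries) | COC(=O)CC(O)=C(C)CC(C)(OO)C[C@H](C)CCCCCCCCc1ccccc1 | intermediate
22 | methyl 2-[(3S,4R,6S)-3-hydroxy-4,6-dimethyl-6-[(2R)-2-methyl-10-phenyldecyl]-1,2-dioxan-3-yl]acetate | COC(=O)C[C@]1(O)OO[C@@](C)(C[C@H](C)CCCCCCCCc2ccccc2)C[C@H]1C | target

Total step count: 8. Longest linear sequence: 8 steps (from 1 or 2 to 22).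

**Steps most likely to fail**

Step 7. The cobalt–oxygen manifold may reduce the intermediate peroxyl radical to the alcohol, oxidise the doubly activated C2 methylene once the β-keto ester is unveiled, or fail to engage the hindered tertiary alcohol. The fallback separates C–C cleavage from C–O bond formation and sets out from 18. Silver-catalysed persulfate ring-opening chlorination with N-chlorosuccinimide (AgNO3 cat., K2S2O8, CH2Cl2/H2O) should give methyl (8R)-6-chloro-4,6,8-trimethyl-3-oxo-16-phenylhexadecanoate F1. Silver-assisted perhydrolysis of the tertiary chloride (AgOTf, H2O2 in Et2O, 0 °C) should then give 19, which closes spontaneously, and the route is rejoined at 20.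

Step 8. Chromatographic discrimination between the isomers may be insufficient, since the two C6 series differ only in the relation of the ring to the remote side-chain centre, or acid-mediated epimerisation at C4 may be incomplete or only weakly biased. The fallback sets out from 20. After equilibration, the mixture would be locked as the methyl peroxyketals (MeOH, cat. TsOH, rt), and the desired isomer, methyl 2-[(3S,4R,6S)-3-methoxy-4,6-dimethyl-6-[(2R)-2-methyl-10-phenyldecyl]-1,2-dioxan-3-yl]acetate F2, separated from the other, now configurationally fixed, isomers. Hydrolysis with aqueous trifluoroacetic acid in THF returns to 22.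

Step 4. Capture of the hindered, fully substituted keteniminium ion by gaseous ethylene may be too slow, so that hydrolytic return to 8 or decomposition of the ion dominates. The fallback reaches the cyclobutanone by ketone spiroannulation and sets out from 4. Chloride 4 is converted (Mg, THF, reflux) into [(2R)-2-methyl-10-phenyldecyl]magnesium chloride F3 and acylated with N-methoxy-N-methylacetamide to give (4R)-4-methyl-12-phenyldodecan-2-one F4. Addition of diphenylsulfonium cyclopropylide (cyclopropyldiphenylsulfonium tetrafluoroborate, KOH, DMSO) should give 2-methyl-2-[(2R)-2-methyl-10-phenyldecyl]-1-oxaspiro[2.2]pentane F5. LiBF4-promoted cyclopropylcarbinyl-to-cyclobutyl ring expansion returns to 12; this sequence builds the C5–C6 bond by 1,2-shift and not by cycloaddition.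

Further compounds
F1 | step 7 | methyl (8R)-6-chloro-4,6,8-trimethyl-3-oxo-16-phenylhexadecanoate | COC(=O)CC(=O)C(C)CC(C)(Cl)C[C@H](C)CCCCCCCCc1ccccc1
F2 | step 8 | methyl 2-[(3S,4R,6S)-3-methoxy-4,6-dimethyl-6-[(2R)-2-methyl-10-phenyldecyl]-1,2-dioxan-3-yl]acetate | COC(=O)C[C@]1(OC)OO[C@@](C)(C[C@H](C)CCCCCCCCc2ccccc2)C[C@H]1C
F3 | step 4 | [(2R)-2-methyl-10-phenyldecyl]magnesium chloride | Cl[Mg]C[C@H](C)CCCCCCCCc1ccccc1
F4 | step 4 | (4R)-4-methyl-12-phenyldodecan-2-one | CC(=O)C[C@H](C)CCCCCCCCc1ccccc1
F5 | step 4 | 2-methyl-2-[(2R)-2-methyl-10-phenyldecyl]-1-oxaspiro[2.2]pentane | CC1(C[C@H](C)CCCCCCCCc2ccccc2)OC13CC3
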